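The data were computed with made-up constants; scatter was added.

The reading of oak falls at 2.0 h, and the curve up to there can be drawn from what oak and birch already show.

| flask | starting material | reagent | scavenger | free catalyst | remark | time |
|---|---|---|---|---|---|---|
| oak | 2 M | 0.80 equiv | 0.50 equiv | 0.097 mol% | the very flask that is asked about, followed so far |  |
| birch | 2 M | 0.80 equiv | 0.50 equiv | 0.19 mol% | run made earlier |  |
| flask | 2.0 M | 0.800 equiv | 0.500 equiv | 0.097 mol% |  | 2.0 h |

| run | time / min | starting material / % | product / % |
|---|---|---|---|
| oak | 2.00 | 98.7 | 2.5 |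
| oak | 3.00 | 97.8 | 2.7 |
| oak | 4.00 | 96.5 | 2.4 |
| oak | 6.00 | 94.8 | 5.1 |
| oak | 10.0 | 91.1 | 7.8 |
| oak | 15.0 | 87.6 | 11.9 |
| oak | 25.0 | 79.4 | 19.9 |
| birch | 10.0 | 83.5 | 15.0 |
| birch | 15.0 | 77.6 | 23.3 |
| birch | 20.0 | 71.3 | 28.5 |
| birch | 30.0 | 61.8 | 38.2 |
| birch | 50.0 | 49.6 | 49.3 |
| birch | 80.0 | 40.0 | 59.6 |
| birch | 120 | 34.2 | 65.8 |

(each reading ± 0.5 percentage points)

1. part of the starting material that has reacted at 2.0 h
2. share of the unused reagent that is free and not bound as idle adduct, at 2.0 h

- amounts and yields of released group count idle adduct too
- what may be going on: reagent + free catalyst <-> catalyst intermediate A; starting material + catalyst intermediate A <-> catalyst intermediate B; catalyst intermediate B -> released group + catalyst intermediate C; catalyst intermediate C <-> free catalyst + product; reagent + released group <-> idle adduct; scavenger + released group -> scavenged by-product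
- the earlier runs do not show how much of reagent is bound; that part of a forecast is a guess

Oak starts at 0.00824 min⁻¹ of the charge over its first 25.0 min, and birch at 0.0165 min⁻¹ over its first 10.0 min. That read ratio of 2.00 stands close to the loading ratio of 1.96, so I put oak on birch's clock. Oak's reading becomes 61.3 min: this is the birch-clock time, a flask's time multiplied by its loading over birch's loading.

The first landmark is a crossing. At 50.0 min birch has reacted 50.4%, and scavenger is charged at 0.500 equiv, so my clock puts the released group made in oak past the scavenger charge at about 1.63 h of oak's own time, before the reading. A chord between birch's readings at 50.0 min and 80.0 min then puts oak at 54.0% reacted, probably a little low on a bending curve. Between 80.0 min and 120 min birch's slope reads 0.00145 min⁻¹, and the ceiling over the curve is 0.800 equiv, the charge of the limiting reagent. My clock gives no free share, since these readings do not show binding.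

The forecast says 54% (50% to 58%) reacted and 91% (78% to 99%) free, holding that “binding looks weak”.

Oak gives 56.5% reacted and 34.3% of the unused reagent free.

    reagent + free catalyst ⇌ catalyst intermediate A (K = 1.50 M⁻¹, k = 0.840 M⁻¹ s⁻¹)
    starting material + catalyst intermediate A ⇌ catalyst intermediate B (K = 3.90 M⁻¹, k = 0.660 M⁻¹ s⁻¹)
    catalyst intermediate B → released group + catalyst intermediate C (k = 42.0 s⁻¹)
    catalyst intermediate C ⇌ free catalyst + product (K = 1.70 M, k = 0.210 s⁻¹)
    reagent + released group ⇌ idle adduct, settled at all times (K = 53.0 M⁻¹)
    scavenger + released group → scavenged by-product (k = 0.0110 M⁻¹ s⁻¹)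

At 2.0 h oak stands 2.5 percentage points above my chord. At 1.00 h, before my crossing, oak still holds 67.3% of its scavenger, yet idle adduct already amounts to 21.8% of the starting material charged, and 46.6% of the unused reagent is free. On a neighbour of oak charged with 0.16 mol% of free catalyst, the birch-clock time is 101 min, where birch's chord gives 63.1%; that neighbour computes to 64.1%.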